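The numbers in the tables come from a simulation with constants of no real substance.

A product excess that stays flat across a run looks like proof that two substrates keep exchanging, but it speaks for the product made between the first reading and the last, not for what stood before the first.

| flask | left-handed substrate | right-handed substrate | coupling partner | free catalyst | racemization catalyst | remark | time |
|---|---|---|---|---|---|---|---|
| eta | 0.40 M | 0.40 M | 2.2 equiv | 0.05 mol% | 0.15 mol% | the very flask that is asked about, followed so far |  |
| delta | 0.40 M | 0.40 M | 3.3 equiv | 0.05 mol% | 0.15 mol% | run made earlier |  |
| flask | 0.40 M | 0.40 M | 2.20 equiv | 0.05 mol% | 0.15 mol% |  | 2.0 min |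

- eta (time / s: left-handed product / %, right-handed product / %): 10.0: 29.3, 6.8; 15.0: 30.4, 7.5; 25.0: 33.1, 7.9; 30.0: 33.2, 7.2; 40.0: 34.8, 7.8; 50.0: 34.5, 8.4; 60.0: 35.4, 8.0
- delta (time / s: left-handed product / %, right-handed product / %): 10.0: 36.9, 9.1; 20.0: 39.7, 10.1; 30.0: 40.3, 9.8; 50.0: 43.0, 10.9; 80.0: 41.9, 10.9; 90.0: 42.4, 11.1; 120: 44.0, 9.9

(scatter of a reading: 0.5 percentage points)

* left-handed product and right-handed product together, in percent of the left-handed substrate and right-handed substrate charged together, at 2.0 min
* excess of left-handed product over right-handed product in the product at 2.0 min
* whether the exchange between left-handed substrate and right-handed substrate keeps pace with the reaction: how far the product's excess at 2.0 min gets from its value without exchange to its value with instant exchange (above 80% keeps pace, below 20% hardly takes part, else lags behind)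

- free catalyst is single-handed; left-handed substrate and right-handed substrate are mirror images of each other, charged as a racemate, each of them at the stated concentration
- an excess is below zero if the other one leads

The useful number here is the turnover count, or turnover number: product formed per free catalyst charged. In the eta run it reads 1440 at 10.0 s and 1740 at 60.0 s, a small late gain. So 83.2% of the turnovers behind the last reading lay before the first. The eta excess of 62.3% to 63.1% therefore describes a product mostly made unseen.

My own reckoning puts the eta flask's total at 2.0 min near its last reading, 43.4%, and withholds "keeps pace", since 83.2% of the product behind that flat excess stood before the first reading. One number is not enough, though. The delta run, with the same catalyst charge and more coupling partner, reads 1840 turnovers at 10.0 s, more than the eta run at 60.0 s, and 2160 at 120 s, so the count moves with the coupling partner.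

The forecast gives 44.5%, 61.5% and keeps pace: “The substrate is therefore staying nearly racemic, so exchange keeps pace”.

The flask gives 44.2% and 63.9%, and the exchange lags behind, getting 43% of the way.

    left-handed substrate + racemization catalyst ⇌ right-handed substrate + racemization catalyst, rate k1*[racemization catalyst]*[left-handed substrate] forward; the back reaction follows from the equilibrium constant (k = 73.0 M⁻¹ s⁻¹)
    coupling partner + free catalyst + right-handed substrate → free catalyst + right-handed product (k = 500 M⁻² s⁻¹)
    coupling partner + free catalyst + left-handed substrate → free catalyst + left-handed product (k = 2900 M⁻² s⁻¹)
    2 free catalyst → spent catalyst (k = 2400 M⁻¹ s⁻¹)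
    2 coupling partner → homo dimer (k = 0.0480 M⁻¹ s⁻¹)

In the flask, at 0.200 min free catalyst stood at 7.99% of its charge, with 36.9% product made and right-handed substrate leading by 16.3% among what was left. Exchange went on afterwards, and at 1.00 min that lead was 1.07%. The neighbour flask with 0.12 mol% of free catalyst gives 50.4% at 2.00 min, yet its count is 840 turnovers, fewer than the 1740 of the eta run's last reading and the 1770 of the flask at that same time.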